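All constants were set for the occasion; the result is computed.

The charge of enzyme cannot stay whole as enzyme in this flask: a balance pairs it into resting dimer, which makes no product, and each resting dimer counts as two of the catalyst.

substrate 15 mM; enzyme 1.5 µM

    2 enzyme ⇌ resting dimer, settled at all times (K1 = 1.6 × 10⁶ L mol⁻¹)
    substrate + enzyme → product + enzyme, rate k2*[substrate]^1.5*[enzyme]/(1 + ([substrate]/Kh2)^1.5) (Kh2 = 7.3 mM, k2 = 1.4 × 10⁵ L¹·⁵ mol⁻¹·⁵ s⁻¹)

- a doubled species enters its step squared and goes two at a time
- a form made of two catalysts counts as two
- charge of substrate (flask): 15 mM

- the form that holds most of the catalyst when 20 % of the substrate are converted (resting dimer / enzyme)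
- its share of the catalyst then
- factor on the rate of making product when 20 % of the substrate are converted if enzyme is charged twice over
- factor on the rate when 20 % of the substrate are converted if enzyme is charged at 8.0 µM instead

Let f be the fraction of the catalyst charge standing as enzyme, and let the load be K1 times that charge, 2.40. Counting the resting dimer twice, the balance says that one equals f plus twice the load times f squared. Solving gives 36.4 %, and I call this fraction the free share. Substrate does not enter the balance, so I hold the free share steady through the run, and the resting dimer at 63.6 % holds more of the catalyst than enzyme does: it is the resting state.

Now I draw product, as a fraction of the substrate charge, against time in this flask. It leaves zero with a slope of 0.00237 s⁻¹. At 20 % conversion the slope is 0.00216 s⁻¹, so the mean of the two puts that point near 88.3 s. The knee lies where substrate equals Kh2, with 48.7 % of the charge left, and the slope there is 0.00159 s⁻¹. Beyond it the curve has no fixed half-life: far out, each halving of what is left takes 1.41 times the one before. The step runs one way, so the level is the whole charge as product.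

At a fixed conversion the substrate part of the rate is the same in two flasks with the same substrate charge, so between such flasks the rate factor is the ratio of free share times charge. With the charge doubled the free share falls to 27.5 %, so I expect a factor of 1.51, less than the factor on the charge.

The forecast names resting dimer at 63.6 % (range 62 % to 65 %), a factor of 1.51 (1.47 to 1.55) for the doubled charge, and 2.62 (2.5 to 2.75) at 8.0 µM, holding that “the rate scales with free enzyme alone”.

The simulation gives resting dimer at 63.6 %, with factors of 1.51 and 2.62. In this flask the making of product ran on 36.4 % of the catalyst from the first reading: enzyme stands at 36.4 % after 8.00 s and 36.4 % after 800 s, while substrate falls to 8.65 %, and 20 % conversion comes at 88.1 s with a rate of 0.0323 mM s⁻¹. In the flask charged at 8.0 µM the free share is 17.9 %, and that share times that charge is 2.62 times the enzyme of the first flask; the simulation's factor there is 2.62.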